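**Retrosynthetic overview**

1. Numbering used throughout: ring C1 (quaternary; carries C7H2OH and the homofarnesyl chain), C2 (carries the arm Ca–Cb–Cc–OH), C3 (exocyclic double bond to C8, which carries CH3 and C9), C4, C5, C6 (C(OH)CH3). The plan rests on this cyclohexane: its fully substituted C3=C8 bond needs C9 on the C2 side, and the C2 arm has its oxygen on the third carbon, where a palladium hydride that has travelled along the arm can be discharged as a carbonyl group.
2. Target 33 ⇐ (MnO2; acid; NaBH4) ⇐ bicyclic aldehyde 30 ⇐ palladium closure of C2–C3 (6-exo) with migration of palladium to Cc, from alkenyl iodide 29 whose iodine already sits cis to C9.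
3. 29 ⇐ anti-carbomagnesiation/iodination of propargylic alcohol 25 (methyl to C8, iodine to C3) ⇐ acetonide 23 of a 1,3-diol.
4. C1 and C6 ⇐ Sharpless epoxidation of tetrasubstituted allylic alcohol 11, addition of an (E)-alkenylzinc reagent to the derived aldehyde, and 1,2-shift of that alkenyl group from C7 to C1 (semipinacol).
5. 11 ⇐ carbomagnesiation of 2-butyn-1-ol with homofarnesylmagnesium iodide (from farnesyl bromide), iodination and Negishi coupling. Rings form in the order oxirane (step 6, opened in step 10), dioxane bridge (step 11), cyclohexane (step 16).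

Key step: step 16

Remark: compound 18 is carried as a mixture of epimers at C7, because that carbinol carbon becomes the carbonyl carbon in step 10; 4-(trimethylsilyl)but-3-yn-1-ol is taken as a commercial reagent. "Homofarnesyl" means the (3E,7E)-4,8,12-trimethyltrideca-3,7,11-trien-1-yl group.

**Route**

Step 1
Reactants: 1 (2E,6E)-farnesyl bromide
Product: 2 homofarnesyl phenyl sulfide
Conditions: thioanisole, n-BuLi, DABCO, THF, 0 °C; then 1, –78 °C → 0 °C
Reagents that add atoms: thioanisole, CSc1ccccc1
Why: SN2 alkylation of phenylthiomethyllithium by the primary allylic bromide (Corey–Seebach thioanisole alkylation) should add one carbon without touching the alkene geometry.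

Step 2
Reactants: 2 homofarnesyl phenyl sulfide
Product: 3 homofarnesyl iodide
Conditions: MeI (excess), NaI, DMF, 75 °C, dark
Reagents that add atoms: methyl iodide, IC
Why: S-methylation gives a sulfonium salt whose primary carbon is displaced by iodide with loss of thioanisole (Corey–Jautelat sulfide-to-iodide exchange), which leaves the three alkenes alone.

Step 3
Reactants: 3 homofarnesyl iodide; 4 2-butyn-1-ol
Product: 7 (2Z)-3-iodo-2-homofarnesylbut-2-en-1-ol (iodine cis to CH2OH), via homofarnesylmagnesium iodide 5 (not isolated), via cyclic alkenylmagnesium alkoxide 6 (not isolated)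
Conditions: 3 (1.5 equiv), Mg, Et2O, rt; 4, i-PrMgCl (1.0 equiv), Et2O, 0 °C; combine, CuI (copper monoiodide, 15 mol %), rt → 35 °C; then I2, THF, –40 → 0 °C
Reagents that add atoms: iodine, [I][I]
Why: CuI-catalysed anti-carbomagnesiation of a 2-alkyn-1-ol magnesium alkoxide (Duboudin reaction) puts the alkyl group on the carbon next to CH2O and the chelated magnesium on the far carbon cis to CH2O, and iodinolysis with retention should give the Z-iodide.

Step 4
Reactants: 8 4-(trimethylsilyl)but-3-yn-1-ol
Product: 9 (4-iodobut-1-yn-1-yl)trimethylsilane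
Conditions: I2, PPh3, imidazole, CH2Cl2, 0 °C → rt
Reagents that add atoms: iodine, [I][I]
Why: Garegg–Samuelsson (Appel-type) iodination of a primary alcohol is a routine SN2 displacement of the oxyphosphonium group.

Step 5
Reactants: 7 (2Z)-3-iodo-2-homofarnesylbut-2-en-1-ol; 9 (4-iodobut-1-yn-1-yl)trimethylsilane
Product: 11 (2Z)-3-methyl-2-homofarnesyl-7-(trimethylsilyl)hept-2-en-6-yn-1-ol (CH2OH cis to the butynyl chain), via alkylzinc iodide 10 (not isolated)
Conditions: 9, Zn dust (activated with 1,2-dibromoethane and Me3SiCl), THF, 40 °C; then 7, Pd(PPh3)4 (5 mol %), THF, 45 °C (2.5 equiv of 10)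
Reagents that add atoms: none
Why: Negishi coupling of a primary alkylzinc iodide with an alkenyl iodide proceeds with retention of alkene geometry, and the excess organozinc should tolerate the free hydroxyl as its zinc alkoxide.

Step 6
Reactants: 11 tetrasubstituted allylic alcohol
Product: 12 [(2S,3R)-3-methyl-2-homofarnesyl-3-[4-(trimethylsilyl)but-3-yn-1-yl]oxiran-2-yl]methanol
Conditions: Ti(OiPr)4 (10 mol %), L-(+)-diethyl tartrate (12 mol %), t-BuOOH (anhydrous, in decane), 4 Å molecular sieves, CH2Cl2, –25 °C
Reagents that add atoms: tert-butyl hydroperoxide, CC(C)(C)OO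
Why: Sharpless asymmetric epoxidation acts only on the allylic alcohol alkene, and the L-(+)-tartrate complex delivers oxygen to the face that gives the (2S,3R)-oxirane, in the same sense as (2S,3R)-epoxynerol, which sets C6 and the provisional configuration of C1.

Step 7
Reactants: 12 epoxy alcohol
Product: 13 (2R,3R)-3-methyl-2-homofarnesyl-3-[4-(trimethylsilyl)but-3-yn-1-yl]oxirane-2-carbaldehyde
Conditions: Dess–Martin periodinane, pyridine, CH2Cl2, 0 °C → rt
Reagents that add atoms: none
Why: Buffered Dess–Martin oxidation of a primary epoxy alcohol gives the epoxy aldehyde, which has no α-hydrogen and so cannot epimerise.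

Step 8
Reactants: 14 3-butyn-1-ol
Product: 15 1-[(but-3-yn-1-yloxy)methyl]-4-methoxybenzene
Conditions: NaH (1.05 equiv), 4-methoxybenzyl chloride, Bu4NI (cat.), THF/DMF, 0 °C → rt
Reagents that add atoms: 4-methoxybenzyl chloride, COc1ccc(CCl)cc1
Why: Williamson etherification of the alkoxide, since one equivalent of hydride removes only the hydroxyl proton and not the alkyne proton.

Step 9
Reactants: 13 epoxy aldehyde; 15 PMB ether of 3-butyn-1-ol
Product: 18 (2E)-1-[(2S,3R)-oxiranyl]-5-[(4-methoxybenzyl)oxy]pent-2-en-1-ol (both carbinol epimers), via alkenylzirconocene chloride 16 (not isolated), via alkenyl(methyl)zinc 17 (not isolated)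
Conditions: 15 (1.6 equiv), Cp2Zr(H)Cl (1.5 equiv), CH2Cl2, rt; Me2Zn (1.5 equiv), toluene, –65 °C; then 13, –65 → 0 °C
Reagents that add atoms: none
Why: Syn hydrozirconation of the terminal alkyne gives the (E)-alkenylzirconocene, transmetalation to zinc and 1,2-addition to the aldehyde (Wipf alkenylzinc addition) spare the oxirane and the silylalkyne, and the new C7 centre need not be controlled because step 10 destroys it.

Step 10
Reactants: 18 epoxy carbinol
Product: 22 (2R,3R)-3-methyl-2-homofarnesyl-2-[(1E)-4-[(4-methoxybenzyl)oxy]but-1-en-1-yl]hept-6-yne-1,3-diol, via trimethylsilyl ether 19 (not isolated), via silyloxy aldehyde 20 (not isolated), via silylated alcohol 21 (not isolated)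
Conditions: Me3SiCl, imidazole, CH2Cl2, 0 °C, aqueous wash; crude 19, BF3·OEt2 (0.3 equiv), CH2Cl2, –78 °C; then NaBH4, MeOH, –78 → 0 °C; then K2CO3, MeOH, rt
Reagents that add atoms: none
Why: In this Lewis-acid-promoted semipinacol rearrangement of a 2,3-epoxy alcohol silyl ether (Suzuki–Tsuchihashi type) the electron-rich alkenyl group on C7 should migrate to C1 anti to the breaking C1–O bond while the C7 oxygen forms the carbonyl, so C1 is set with inversion and C6 keeps its oxygen with retention, after which reduction in the flask removes the retro-aldol-prone aldehyde and methanolysis removes both silyl groups.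

Step 11
Reactants: 22 alkynyl 1,3-diol
Product: 23 (4R,5R)-4-(but-3-yn-1-yl)-2,2,4-trimethyl-5-homofarnesyl-5-[(1E)-4-[(4-methoxybenzyl)oxy]but-1-en-1-yl]-1,3-dioxane
Conditions: 2,2-dimethoxypropane, PPTS (cat.), CH2Cl2, rt
Reagents that add atoms: 2,2-dimethoxypropane, COC(C)(C)OC
Why: Acid-catalysed transketalisation ties the primary C7 hydroxyl and the tertiary C6 hydroxyl into a six-membered acetonide, which protects both and later fixes the conformation of the cyclisation.

Step 12
Reactants: 23 acetonide
Product: 25 propargylic alcohol (the butynyl chain of 23 extended to CH2CH2C≡CCH2OH), via lithium acetylide 24 (not isolated)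
Conditions: n-BuLi (1.1 equiv), THF, –78 °C; paraformaldehyde, –78 °C → rt
Reagents that add atoms: formaldehyde (from paraformaldehyde), C=O
Why: Deprotonation of the terminal alkyne, the only acidic site, and addition of the acetylide to formaldehyde supplies C9 with the free hydroxyl needed to direct the next step.

Step 13
Reactants: 25 propargylic alcohol
Product: 27 (2Z)-3-iodo-2-methylpent-2-en-1-ol carrying the dioxane on C5 (iodine on C3 cis to C9H2OH), via cyclic alkenylmagnesium alkoxide 26 (not isolated)
Conditions: MeMgBr (5 equiv), CuI (0.3 equiv), Et2O/toluene, 0 → 40 °C; then I2, THF, –40 → 0 °C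
Reagents that add atoms: methylmagnesium bromide, C[Mg]Br; iodine, [I][I]
Why: A second Duboudin anti-carbomagnesiation, driven by a large excess of the cheap Grignard reagent, places methyl on C8 and the chelated magnesium on C3 cis to C9, and iodinolysis with retention fixes the geometry that the ring closure will copy.

Step 14
Reactants: 27 iodoalkenol
Product: 28 tert-butyldimethylsilyl ether of 27 at C9
Conditions: TBSCl, imidazole, DMF, 0 °C → rt
Reagents that add atoms: tert-butyldimethylsilyl chloride, CC(C)(C)[Si](C)(C)Cl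
Why: Silylation of the only free hydroxyl blocks the cis-disposed allylic alcohol, which could otherwise be oxidised by the alkenylpalladium intermediate through alkoxide β-hydride loss.

Step 15
Reactants: 28 silyl ether
Product: 29 acetonide-bridged alkenyl iodide with a free (E)-homoallylic alcohol arm on C1
Conditions: DDQ (1.3 equiv), CH2Cl2/pH 7 buffer (10:1), 0 °C
Reagents that add atoms: none
Why: Oxidative cleavage of the 4-methoxybenzyl ether by DDQ frees the Cc hydroxyl without affecting the silyl ether, the acetonide, the alkenyl iodide or the unactivated alkenes.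

Step 16
Reactants: 29 alkenyl iodide
Product: 30 bicyclic aldehyde: cyclohexane (1R,2S,6R) cis-fused to the 2,2-dimethyl-1,3-dioxane through C1 and C6, exocyclic C3=C8 with C9H2OTBS cis to C2, and a CH2CH2CHO arm on C2
Conditions: Pd(OAc)2 (10 mol %), PPh3 (20 mol %), Ag2CO3 (1.5 equiv), MeCN, degassed, 60 °C
Reagents that add atoms: none
Why: Zerovalent palladium, formed in the flask from Pd(OAc)2 and the phosphine, adds to the C3–I bond with retention, so palladium sits cis to C9 as the iodine did; Ag2CO3 strips iodide and the cationic alkenylpalladium inserts the C2=Ca alkene syn in a 6-exo-trig Heck closure that forms C2–C3 and the cyclohexane. The alkylpalladium at Ca then loses hydride toward Cb, reinserts to place palladium on Cb, and a second elimination at Cc gives the enol of the aldehyde, while base returns the palladium hydride to zerovalent palladium; the closest known reactions are the redox-relay Heck coupling of alkenols with alkenyl electrophiles and the older Heck vinylation of unsaturated alcohols to carbonyl compounds. C2 is set in the chair-like insertion transition state: the C2–Ca bond must lie over the Pd–C3 bond, hence roughly perpendicular to the C4–C3=C8 plane and axial, and of the two axial arrangements the one with Ca syn to the acetonide oxygen on C6 avoids a 1,3-diaxial clash with the C6 methyl and gives the (2S) epimer. The step needs exo over endo closure, which the tether length and the 1,2-disubstituted alkene favour, and hydride loss away from the ring C2–H, which is helped because loss toward C2 would build a twisted 1,2-bis(alkylidene)cyclohexane strained against C9 and because, at cationic palladium, hydride elimination is reversible while carbonyl formation at Cc is not. The C3=C8 geometry is carried over unchanged by the stereoretentive palladium cycle, and the trisubstituted chain alkenes are too remote and too hindered to compete for insertion.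

Step 17
Reactants: 30 bicyclic aldehyde
Product: 31 primary alcohol (arm CH2CH2CH2OH), otherwise as 30
Conditions: NaBH4, MeOH, 0 °C
Reagents that add atoms: none
Why: Borohydride reduction of the only carbonyl group returns Cc to the alcohol level required in the target.

Step 18
Reactants: 31 alcohol
Product: 32 tetraol: (1R,2S,6R)-cyclohexane with C7H2OH, C6–OH, CcH2OH and the allylic C9H2OH
Conditions: AcOH/THF/H2O (3:1:1), 35 °C
Reagents that add atoms: none
Why: Mild aqueous acid hydrolyses both the primary silyl ether and the strained acetonide, and doing so before the enal exists keeps the final, isomerisable chromophore away from acid.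

Step 19
Reactants: 32 tetraol
Product: 33 target CNP0284886.2
Conditions: MnO2 (activated, excess), CH2Cl2, rt
Reagents that add atoms: none
Why: Activated MnO2 oxidises allylic alcohols far faster than saturated primary or tertiary ones, so only C9 is taken to the aldehyde and the C3=C8 geometry is untouched.

**Compound list**

1 | (2E,6E)-farnesyl bromide | CC(C)=CCC/C(C)=C/CC/C(C)=C/CBr | starting material
2 | homofarnesyl phenyl sulfide | CC(C)=CCC/C(C)=C/CC/C(C)=C/CCSc1ccccc1 | intermediate
3 | homofarnesyl iodide | CC(C)=CCC/C(C)=C/CC/C(C)=C/CCI | intermediate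
4 | 2-butyn-1-ol | CC#CCO | starting material
5 | homofarnesylmagnesium iodide | CC(C)=CCC/C(C)=C/CC/C(C)=C/CC[Mg]I | intermediate
6 | cyclic alkenylmagnesium alkoxide (3-methyl-4-homofarnesyl-2,5-dihydro-1,2-oxamagnesole) | CC(C)=CCC/C(C)=C/CC/C(C)=C/CCC1=C(C)[Mg]OC1 | intermediate
7 | (2Z)-3-iodo-2-homofarnesylbut-2-en-1-ol | CC(C)=CCC/C(C)=C/CC/C(C)=C/CC/C(CO)=C(\C)I | intermediate
8 | 4-(trimethylsilyl)but-3-yn-1-ol | C[Si](C)(C)C#CCCO | starting material
9 | (4-iodobut-1-yn-1-yl)trimethylsilane | C[Si](C)(C)C#CCCI | intermediate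
10 | [4-(trimethylsilyl)but-3-yn-1-yl]zinc iodide | C[Si](C)(C)C#CCC[Zn]I | intermediate
11 | (2Z)-3-methyl-2-homofarnesyl-7-(trimethylsilyl)hept-2-en-6-yn-1-ol | CC(C)=CCC/C(C)=C/CC/C(C)=C/CC/C(CO)=C(\C)CCC#C[Si](C)(C)C | intermediate
12 | [(2S,3R)-3-methyl-2-homofarnesyl-3-[4-(trimethylsilyl)but-3-yn-1-yl]oxiran-2-yl]methanol | CC(C)=CCC/C(C)=C/CC/C(C)=C/CC[C@@]1(CO)O[C@]1(C)CCC#C[Si](C)(C)C | intermediate
13 | (2R,3R)-3-methyl-2-homofarnesyl-3-[4-(trimethylsilyl)but-3-yn-1-yl]oxirane-2-carbaldehyde | CC(C)=CCC/C(C)=C/CC/C(C)=C/CC[C@@]1(C=O)O[C@]1(C)CCC#C[Si](C)(C)C | intermediate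
14 | 3-butyn-1-ol | C#CCCO | starting material
15 | 1-[(but-3-yn-1-yloxy)methyl]-4-methoxybenzene | C#CCCOCc1ccc(OC)cc1 | intermediate
16 | (E)-alkenylzirconocene chloride from 15 | COc1ccc(COCC/C=C/[Zr](Cl)(C2C=CC=C2)C2C=CC=C2)cc1 | intermediate
17 | (E)-alkenyl(methyl)zinc from 16 | COc1ccc(COCC/C=C/[Zn]C)cc1 | intermediate
18 | (2E)-1-[(2S,3R)-oxiranyl]-5-[(4-methoxybenzyl)oxy]pent-2-en-1-ol, both carbinol epimers | CC(C)=CCC/C(C)=C/CC/C(C)=C/CC[C@@]1(C(O)/C=C/CCOCc2ccc(OC)cc2)O[C@]1(C)CCC#C[Si](C)(C)C | intermediate
19 | trimethylsilyl ether of 18 | CC(C)=CCC/C(C)=C/CC/C(C)=C/CC[C@@]1(C(O[Si](C)(C)C)/C=C/CCOCc2ccc(OC)cc2)O[C@]1(C)CCC#C[Si](C)(C)C | intermediate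
20 | (2S,3R)-2-homofarnesyl-3-methyl-2-[(1E)-4-[(4-methoxybenzyl)oxy]but-1-en-1-yl]-7-(trimethylsilyl)-3-(trimethylsilyloxy)hept-6-ynal | CC(C)=CCC/C(C)=C/CC/C(C)=C/CC[C@](C=O)(/C=C/CCOCc1ccc(OC)cc1)[C@](C)(O[Si](C)(C)C)CCC#C[Si](C)(C)C | intermediate
21 | (2R,3R)-primary alcohol from 20, still O- and C-silylated | CC(C)=CCC/C(C)=C/CC/C(C)=C/CC[C@](CO)(/C=C/CCOCc1ccc(OC)cc1)[C@](C)(O[Si](C)(C)C)CCC#C[Si](C)(C)C | intermediate
22 | (2R,3R)-3-methyl-2-homofarnesyl-2-[(1E)-4-[(4-methoxybenzyl)oxy]but-1-en-1-yl]hept-6-yne-1,3-diol | CC(C)=CCC/C(C)=C/CC/C(C)=C/CC[C@](CO)(/C=C/CCOCc1ccc(OC)cc1)[C@](C)(O)CCC#C | intermediate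
23 | (4R,5R)-4-(but-3-yn-1-yl)-2,2,4-trimethyl-5-homofarnesyl-5-[(1E)-4-[(4-methoxybenzyl)oxy]but-1-en-1-yl]-1,3-dioxane | CC(C)=CCC/C(C)=C/CC/C(C)=C/CC[C@]1(COC(C)(C)O[C@]1(C)CCC#C)/C=C/CCOCc1ccc(OC)cc1 | intermediate
24 | lithium acetylide of 23 | CC(C)=CCC/C(C)=C/CC/C(C)=C/CC[C@]1(COC(C)(C)O[C@]1(C)CCC#C[Li])/C=C/CCOCc1ccc(OC)cc1 | intermediate
25 | propargylic alcohol (5-hydroxypent-3-yn-1-yl chain on the dioxane C4) | CC(C)=CCC/C(C)=C/CC/C(C)=C/CC[C@]1(COC(C)(C)O[C@]1(C)CCC#CCO)/C=C/CCOCc1ccc(OC)cc1 | intermediate
26 | cyclic alkenylmagnesium alkoxide from 25 (magnesium on C3, methyl on C8) | CC(C)=CCC/C(C)=C/CC/C(C)=C/CC[C@]1(COC(C)(C)O[C@]1(C)CCC2=C(C)CO[Mg]2)/C=C/CCOCc1ccc(OC)cc1 | intermediate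
27 | (Z)-iodoalkenol (iodine on C3 cis to C9H2OH), PMB ether at Cc | CC(C)=CCC/C(C)=C/CC/C(C)=C/CC[C@]1(COC(C)(C)O[C@]1(C)CC/C(I)=C(\C)CO)/C=C/CCOCc1ccc(OC)cc1 | intermediate
28 | C9 tert-butyldimethylsilyl ether of 27 | CC(C)=CCC/C(C)=C/CC/C(C)=C/CC[C@]1(COC(C)(C)O[C@]1(C)CC/C(I)=C(\C)CO[Si](C)(C)C(C)(C)C)/C=C/CCOCc1ccc(OC)cc1 | intermediate
29 | acetonide-bridged alkenyl iodide with free (E)-homoallylic alcohol arm (cyclisation precursor) | CC(C)=CCC/C(C)=C/CC/C(C)=C/CC[C@]1(COC(C)(C)O[C@]1(C)CC/C(I)=C(\C)CO[Si](C)(C)C(C)(C)C)/C=C/CCO | intermediate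
30 | bicyclic acetonide aldehyde, (1R,2S,6R), C9 silyl ether, arm CH2CH2CHO | CC(C)=CCC/C(C)=C/CC/C(C)=C/CC[C@]1(COC2(C)C)[C@@H](CCC=O)/C(=C(/C)CO[Si](C)(C)C(C)(C)C)CC[C@@]1(C)O2 | intermediate
31 | bicyclic acetonide alcohol, arm CH2CH2CH2OH | CC(C)=CCC/C(C)=C/CC/C(C)=C/CC[C@]1(COC2(C)C)[C@@H](CCCO)/C(=C(/C)CO[Si](C)(C)C(C)(C)C)CC[C@@]1(C)O2 | intermediate
32 | (1R,2S,6R)-tetraol with allylic C9H2OH | CC(C)=CCC/C(C)=C/CC/C(C)=C/CC[C@]1(CO)[C@@H](CCCO)/C(=C(/C)CO)CC[C@@]1(C)O | intermediate
33 | CNP0284886.2 | CC(C)=CCC/C(C)=C/CC/C(C)=C/CC[C@]1(CO)[C@@H](CCCO)/C(=C(/C)C=O)CC[C@@]1(C)O | target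

**Step count**

Total steps: 19. Longest linear sequence: 17 steps (1, 2, 3, 5, 6, 7, 9 to 19); steps 4 and 8 prepare side fragments.

**Steps most likely to fail**

Step 16. After ring closure the alkylpalladium may lose hydride toward the ring C2–H or let go of an intermediate alkene before it reaches Cc, and insertion may take place on the other face of the alkene. The fallback gives up the chain walk and intercepts the alkylpalladium with hydride. It sets out from 28, which still carries the 4-methoxybenzyl ether. A reductive Heck cyclisation (Pd(OAc)2, PPh3, HCO2Na, Bu4NCl, DMF, 80 °C) should give the bicyclic PMB ether with a saturated arm F1. DDQ in buffered CH2Cl2 then removes the benzyl group, and the route is rejoined at 31.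

Step 10. The oxirane may ionise at C6 instead of C1, hydride instead of the alkenyl group may migrate in one of the C7 epimers, or a cation may be trapped by the nearest chain alkene. The fallback replaces the silyl ether and external Lewis acid by a samarium-alkoxide-directed shift in which the aldehyde is reduced as it forms. It sets out from the free carbinol 18, treated with SmI2 (catalytic) and benzaldehyde in THF (tandem semipinacol/Tishchenko reaction known for secondary α-hydroxy epoxides). The product should be the 1,3-diol monobenzoate F2, with the benzoate on the C6 oxygen and C7 already at the alcohol level. NaOMe in MeOH at 40 °C then removes the benzoate and the alkynyl silyl group, and the route is rejoined at 22.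

Step 3. Carbometalation of an internal alkynol by a primary alkyl Grignard reagent used in small excess may be slow, so that protonolysis and homocoupling of the Grignard reagent win. The fallback builds the tetrasubstituted alkene from a β-keto ester instead. It sets out from 3. Alkylation of the sodium enolate of ethyl acetoacetate with 3 (NaH, THF/DMF) gives the racemic keto ester F3. Triflation of its chelated sodium enolate (NaH, Tf2O, CH2Cl2, 0 °C) gives the (Z)-enol triflate F4, with the triflate cis to the ester. Negishi coupling with zinc reagent 10 (Pd(PPh3)4, THF, 45 °C) replaces the triflate with retention to give the enoate F5. DIBAL-H in CH2Cl2 at –78 °C reduces the ester, and the route is rejoined at 11.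

Further compounds
F1 | step 16 | bicyclic acetonide with saturated CH2CH2CH2O-PMB arm on C2 and C9 silyl ether, (1R,2S,6R) | CC(C)=CCC/C(C)=C/CC/C(C)=C/CC[C@]1(COC2(C)C)[C@@H](CCCOCc3ccc(OC)cc3)/C(=C(/C)CO[Si](C)(C)C(C)(C)C)CC[C@@]1(C)O2
F2 | step 10 | (2R,3R)-1,3-diol 3-benzoate, C-silylated analogue of 22 | CC(C)=CCC/C(C)=C/CC/C(C)=C/CC[C@](CO)(/C=C/CCOCc1ccc(OC)cc1)[C@](C)(OC(=O)c1ccccc1)CCC#C[Si](C)(C)C
F3 | step 3 | ethyl 2-acetyl-(5E,9E)-6,10,14-trimethylpentadeca-5,9,13-trienoate (racemic) | CCOC(=O)C(CC/C=C(\C)CC/C=C(\C)CCC=C(C)C)C(C)=O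
F4 | step 3 | ethyl (2Z)-2-homofarnesyl-3-[(trifluoromethylsulfonyl)oxy]but-2-enoate | CCOC(=O)/C(CC/C=C(\C)CC/C=C(\C)CCC=C(C)C)=C(\OS(=O)(=O)C(F)(F)F)C
F5 | step 3 | ethyl (2Z)-3-methyl-2-homofarnesyl-7-(trimethylsilyl)hept-2-en-6-ynoate | CCOC(=O)/C(CC/C=C(\C)CC/C=C(\C)CCC=C(C)C)=C(\CCC#C[Si](C)(C)C)C
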